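C1 is the ring-fusion carbon with the angular methyl, C2/C3 the ring A methylenes, C4 the isopropyl carbinol, C5 the ring-fusion CH, C6 the acyloxy carbon, and C7, C8(Me)=C9, C10 complete ring B; β is the face of the angular methyl.
Retrosynthesis: cut the C6–O acyl bond, take C6–OH back to a ketone and C4–OH/C5–H back to a 4,5-epoxide of a C4=C5 alkene, open ring B at C8=C9 (metathesis) and C6–C7 (methallylation), cut C4–isopropyl (enol triflate), open ring A at C1–C5 (C–H insertion) and cut C4–C5 (aldehyde homologation).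
Enabling feature: C1 carries a methyl and two CH2 arms (C2, C10), the same array as the stereocentre of (S)-citronellol. Its fourth bond runs to C5, which lies between the oxygenated carbons C4 and C6 and is the fifth atom from C1 along C2–C3–C4, so a keto ester carbenoid at C5 can replace the C1 hydrogen and close ring A.
Forward: citronellol chain, diazo keto ester, ring A (step 5), isopropyl at C4, ring B by ring-closing metathesis (step 14), oxygenation of C4/C5/C6, ester.
Stereochemistry: C1 comes from (S)-citronellol and is kept by the retentive insertion; a reagent-set temporary C6 carbinol directs the β-epoxide and thereby C4; C5 is set by α-protonation of a samarium enolate; the final C6 by hydride delivery from the C4 hydroxyl.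

Key step: step 5

Remark: ethyl diazoacetate is used as the diazo component because it is the common commercial diazoacetate; the ester alkyl is a spectator and is lost in step 11.

Step 1
Reactants: 1 (S)-citronellol
Product: 2 tert-butyl{[(3S)-3,7-dimethyloct-6-en-1-yl]oxy}dimethylsilane
Conditions: TBSCl, imidazole, DMF, rt
Reagents that add atoms: tert-butyldimethylsilyl chloride, CC(C)(C)[Si](C)(C)Cl
Why: Imidazole-promoted silyl ether formation on a primary alcohol; the stereocentre is not touched.

Step 2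
Reactants: 2 tert-butyl{[(3S)-3,7-dimethyloct-6-en-1-yl]oxy}dimethylsilane
Product: 4 (4S)-6-[(tert-butyldimethylsilyl)oxy]-4-methylhexanal, via secondary ozonide 3 (not isolated)
Conditions: O3, CH2Cl2, −78 °C; then PPh3, −78 °C to rt
Reagents that add atoms: ozone, [O-][O+]=O
Why: Ozonolysis with reductive work-up (Criegee mechanism) cleaves the only alkene to the aldehyde that becomes C4; the silyl ether is inert and the stereocentre is remote from the carbonyl.

Step 3
Reactants: 4 (4S)-6-[(tert-butyldimethylsilyl)oxy]-4-methylhexanal; 5 ethyl diazoacetate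
Product: 6 ethyl (6S)-8-[(tert-butyldimethylsilyl)oxy]-6-methyl-3-oxooctanoate
Conditions: SnCl2 (10 mol%), CH2Cl2, rt
Reagents that add atoms: none
Why: Roskamp homologation: SnCl2-activated addition of the diazo ester to the aldehyde and 1,2-hydride shift with loss of N2 gives the β-keto ester and forms the C4–C5 bond.

Step 4
Reactants: 6 ethyl (6S)-8-[(tert-butyldimethylsilyl)oxy]-6-methyl-3-oxooctanoate
Product: 7 ethyl (6S)-8-[(tert-butyldimethylsilyl)oxy]-2-diazo-6-methyl-3-oxooctanoate
Conditions: 4-acetamidobenzenesulfonyl azide, Et3N, MeCN, 0 °C to rt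
Reagents that add atoms: 4-acetamidobenzenesulfonyl azide, CC(=O)Nc1ccc(cc1)S(=O)(=O)N=[N+]=[N-]
Why: Regitz diazo transfer to the doubly activated methylene (C5) is a standard route to α-diazo-β-keto esters.

Step 5
Reactants: 7 ethyl (6S)-8-[(tert-butyldimethylsilyl)oxy]-2-diazo-6-methyl-3-oxooctanoate
Product: 8 ethyl (1R,2R)-2-{2-[(tert-butyldimethylsilyl)oxy]ethyl}-2-methyl-5-oxocyclopentane-1-carboxylate
Conditions: Rh2(OAc)4 (1 mol%), CH2Cl2, rt
Reagents that add atoms: none
Why: Rh2(OAc)4 (divalent rhodium) expels N2 from 7 to give an electrophilic rhodium carbenoid at C5 which, flanked by two carbonyl groups and so without a 1,2-hydride shift open to it, inserts into the C1–H bond through a concerted three-centre C5···H···C1 transition state with release of the catalyst. The closest known reaction type is the intramolecular 1,5 C–H insertion of α-diazo-β-keto esters to 2-alkoxycarbonylcyclopentanones. Ring A closes in the 1,5 mode: the five-membered ring C1–C2–C3–C4–C5 forms by C1–C5 bonding through a chair-like six-atom array that includes the migrating hydrogen. The new quaternary stereocentre C1 is controlled by the citronellol stereocentre itself, since carbon enters on the face that the hydrogen leaves (retention); C5 is formed as an epimerisable, largely enolised centre (drawn as one epimer) and is erased in step 6. The step needs site selectivity, and the substrate secures it because the methine C1–H is the only C–H that leads to a five-membered ring and is also the most electron-rich, while the C9 hydrogens next to the silyloxy group, the methyl hydrogens and the C10 hydrogens could react only through six- or seven-membered rings.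

Step 6
Reactants: 8 ethyl (1R,2R)-2-{2-[(tert-butyldimethylsilyl)oxy]ethyl}-2-methyl-5-oxocyclopentane-1-carboxylate
Product: 10 ethyl (5R)-5-{2-[(tert-butyldimethylsilyl)oxy]ethyl}-5-methyl-2-[(trifluoromethanesulfonyl)oxy]cyclopent-1-ene-1-carboxylate, via sodium enolate 9 (not isolated)
Conditions: NaH, THF, 0 °C; then PhNTf2, 0 °C to rt
Reagents that add atoms: N-phenylbis(trifluoromethanesulfonimide), O=S(=O)(N(c1ccccc1)S(=O)(=O)C(F)(F)F)C(F)(F)F
Why: O-sulfonylation of the β-keto ester enolate gives the enol triflate at C4=C5, so both C5 epimers of 8 converge.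

Step 7
Reactants: 10 ethyl (5R)-5-{2-[(tert-butyldimethylsilyl)oxy]ethyl}-5-methyl-2-[(trifluoromethanesulfonyl)oxy]cyclopent-1-ene-1-carboxylate
Product: 11 ethyl (5R)-5-{2-[(tert-butyldimethylsilyl)oxy]ethyl}-5-methyl-2-(propan-2-yl)cyclopent-1-ene-1-carboxylate
Conditions: i-PrMgCl (3 equiv), CuI (1.5 equiv), THF, −78 to −30 °C
Reagents that add atoms: isopropylmagnesium chloride, CC(C)[Mg]Cl
Why: Organocuprate coupling with a β-triflyloxy enoate (conjugate addition then loss of triflate) puts the isopropyl group on C4 and leaves the tetrasubstituted C4=C5 enoate; no free Grignard reagent remains to attack the ester.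

Step 8
Reactants: 11 ethyl (5R)-5-{2-[(tert-butyldimethylsilyl)oxy]ethyl}-5-methyl-2-(propan-2-yl)cyclopent-1-ene-1-carboxylate
Product: 12 ethyl (5R)-5-(2-hydroxyethyl)-5-methyl-2-(propan-2-yl)cyclopent-1-ene-1-carboxylate
Conditions: HF·pyridine, THF/pyridine, 0 °C to rt
Reagents that add atoms: none
Why: Fluoride-mediated desilylation; the mildly acidic medium is chosen so that no alkoxide is formed that could lactonise onto the hindered conjugated ester.

Step 9
Reactants: 12 ethyl (5R)-5-(2-hydroxyethyl)-5-methyl-2-(propan-2-yl)cyclopent-1-ene-1-carboxylate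
Product: 13 ethyl (5R)-5-methyl-5-(2-oxoethyl)-2-(propan-2-yl)cyclopent-1-ene-1-carboxylate
Conditions: Dess–Martin periodinane, NaHCO3, CH2Cl2, 0 °C to rt
Reagents that add atoms: none
Why: Dess–Martin oxidation of the primary alcohol to the C9 aldehyde, which has a quaternary β-carbon and no stereocentre that could epimerise.

Step 10
Reactants: 13 ethyl (5R)-5-methyl-5-(2-oxoethyl)-2-(propan-2-yl)cyclopent-1-ene-1-carboxylate
Product: 14 ethyl (5R)-5-methyl-2-(propan-2-yl)-5-(prop-2-en-1-yl)cyclopent-1-ene-1-carboxylate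
Conditions: Ph3PCH3Br, KN(SiMe3)2, THF, 0 °C; then 13, −78 to 0 °C
Reagents that add atoms: methyltriphenylphosphonium bromide, C[P+](c1ccccc1)(c1ccccc1)c1ccccc1.[Br-]
Why: Wittig methylenation; the unstabilised ylide reacts with the aldehyde far faster than with the hindered conjugated ester and supplies the alkene carbon that is later lost as ethene.

Step 11
Reactants: 14 ethyl (5R)-5-methyl-2-(propan-2-yl)-5-(prop-2-en-1-yl)cyclopent-1-ene-1-carboxylate
Product: 15 [(5R)-5-methyl-2-(propan-2-yl)-5-(prop-2-en-1-yl)cyclopent-1-en-1-yl]methanol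
Conditions: i-Bu2AlH (2.5 equiv), CH2Cl2, −78 to 0 °C
Reagents that add atoms: none
Why: 1,2-Reduction of a conjugated ester by i-Bu2AlH to the allylic alcohol; the isolated alkene is inert.

Step 12
Reactants: 15 [(5R)-5-methyl-2-(propan-2-yl)-5-(prop-2-en-1-yl)cyclopent-1-en-1-yl]methanol
Product: 16 (5R)-5-methyl-2-(propan-2-yl)-5-(prop-2-en-1-yl)cyclopent-1-ene-1-carbaldehyde
Conditions: Dess–Martin periodinane, NaHCO3, CH2Cl2, 0 °C to rt
Reagents that add atoms: none
Why: Dess–Martin oxidation of an allylic alcohol to the enal (C6), which has no α-hydrogen and cannot isomerise.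

Step 13
Reactants: 16 (5R)-5-methyl-2-(propan-2-yl)-5-(prop-2-en-1-yl)cyclopent-1-ene-1-carbaldehyde
Product: 18 (1R)-3-methyl-1-[(5R)-5-methyl-2-(propan-2-yl)-5-(prop-2-en-1-yl)cyclopent-1-en-1-yl]but-3-en-1-ol, via borinic ester 17 (not isolated)
Conditions: B-(2-methylallyl)diisopinocampheylborane of the (−)-α-pinene series [from the (−)-α-pinene-derived Ipc2BOMe and CH2=C(CH3)CH2MgCl, Et2O, −78 °C to rt], then 16, Et2O, −78 °C; then NaOH, H2O2, 0 °C to rt
Reagents that add atoms: B-(2-methylallyl)diisopinocampheylborane, CC(=C)CB([C@H]1C[C@H]2C[C@@H]([C@@H]1C)C2(C)C)[C@H]1C[C@H]2C[C@@H]([C@@H]1C)C2(C)C, formed in the flask from 2-methylallylmagnesium chloride, CC(=C)C[Mg]Cl, and B-methoxydiisopinocampheylborane, COB([C@H]1C[C@H]2C[C@@H]([C@@H]1C)C2(C)C)[C@H]1C[C@H]2C[C@@H]([C@@H]1C)C2(C)C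
Why: Brown asymmetric methallylboration through a closed chair (Zimmerman–Traxler) transition state, in which the (−)-α-pinene-derived isopinocampheyl groups send the methallyl group to the Re face of the aldehyde; this sets C6 as R (the β-hydroxyl after ring closure) under reagent control, the remote C1 centre exerting no bias, and forms the C6–C7 bond.

Step 14
Reactants: 18 (1R)-3-methyl-1-[(5R)-5-methyl-2-(propan-2-yl)-5-(prop-2-en-1-yl)cyclopent-1-en-1-yl]but-3-en-1-ol
Product: 19 (4R,8aR)-6,8a-dimethyl-3-(propan-2-yl)-1,2,4,5,8,8a-hexahydroazulen-4-ol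
Conditions: RuCl2(=CHPh)(PCy3)(H2IMes) (second-generation Grubbs catalyst, 5 mol%), CH2Cl2 (dilute), 40 °C
Reagents that add atoms: none
Why: Ring-closing metathesis of a monosubstituted with a 1,1-disubstituted alkene closes the seven-membered ring B with the trisubstituted C8=C9 bond; the two chains sit on adjacent ring atoms C1 and C5 and the tetrasubstituted C4=C5 bond does not engage the catalyst.

Step 15
Reactants: 19 (4R,8aR)-6,8a-dimethyl-3-(propan-2-yl)-1,2,4,5,8,8a-hexahydroazulen-4-ol
Product: 20 (1R,4R,5S,6R)-4,5-epoxydauc-8-en-6-ol (4β,5β-epoxide of 19; locants of the plan)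
Conditions: VO(acac)2 (5 mol%), t-BuOOH, CH2Cl2, 0 °C
Reagents that add atoms: tert-butyl hydroperoxide, CC(C)(C)OO
Why: Hydroxyl-directed epoxidation: the vanadate ester of the C6 hydroxyl, held out of the alkene plane by 1,3-allylic strain with the isopropyl group, delivers oxygen to the allylic C4=C5 bond on the hydroxyl (β) face, which fixes C4–O as β; the merely homoallylic C8=C9 bond should react much more slowly.

Step 16
Reactants: 20 (1R,4R,5S,6R)-4,5-epoxydauc-8-en-6-ol
Product: 21 (1R,4R,5R)-4,5-epoxydauc-8-en-6-one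
Conditions: Dess–Martin periodinane, NaHCO3, CH2Cl2, 0 °C to rt
Reagents that add atoms: none
Why: Dess–Martin oxidation under buffered, non-basic conditions gives the α,β-epoxy ketone without opening the epoxide or moving the C8=C9 bond into conjugation.

Step 17
Reactants: 21 (1R,4R,5R)-4,5-epoxydauc-8-en-6-one
Product: 22 (3R,3aR,8aR)-3-hydroxy-6,8a-dimethyl-3-(propan-2-yl)-2,3,3a,5,8,8a-hexahydroazulen-4(1H)-one
Conditions: SmI2 (2.5 equiv), THF/MeOH, −78 °C
Reagents that add atoms: none
Why: SmI2 (divalent samarium) reduction of an α,β-epoxy ketone: ketyl formation, cleavage of the C5–O bond and a second electron give a samarium enolate, while the C4–O bond and its β configuration stay intact; methanol should protonate C5 from the α face, away from the angular methyl and the samarium-bound C4 oxygen, which also leads to the trans-fused ketone expected to be the more stable (carbonyl cis to the C4 hydroxyl, trans to the isopropyl group).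

Step 18
Reactants: 22 (3R,3aR,8aR)-3-hydroxy-6,8a-dimethyl-3-(propan-2-yl)-2,3,3a,5,8,8a-hexahydroazulen-4(1H)-one
Product: 23 (3R,3aS,4S,8aR)-6,8a-dimethyl-3-(propan-2-yl)-1,2,3,3a,4,5,8,8a-octahydroazulene-3,4-diol
Conditions: Me4NBH(OAc)3 (5 equiv), MeCN/AcOH, −30 to −20 °C
Reagents that add atoms: none
Why: Hydroxyl-directed anti reduction of a β-hydroxy ketone (Evans–Saksena): the C4 hydroxyl exchanges onto boron and delivers hydride within a six-membered transition state to the β face of C6, giving the 6α-alcohol (1,3-anti diol) against the intrinsic preference of an external hydride.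

Step 19
Reactants: 24 (2E)-3-(4-hydroxyphenyl)prop-2-enoic acid (p-coumaric acid)
Product: 26 (2E)-3-{4-[(tert-butyldimethylsilyl)oxy]phenyl}prop-2-enoic acid, via silyl ester 25 (not isolated)
Conditions: TBSCl (2.5 equiv), imidazole, DMF, rt; then AcOH/THF/H2O, rt
Reagents that add atoms: tert-butyldimethylsilyl chloride, CC(C)(C)[Si](C)(C)Cl
Why: Exhaustive silylation followed by selective hydrolysis of the far more labile silyl ester leaves the phenol protected and the acid free.

Step 20
Reactants: 23 (3R,3aS,4S,8aR)-6,8a-dimethyl-3-(propan-2-yl)-1,2,3,3a,4,5,8,8a-octahydroazulene-3,4-diol; 26 (2E)-3-{4-[(tert-butyldimethylsilyl)oxy]phenyl}prop-2-enoic acid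
Product: 27 (3R,3aS,4S,8aR)-3-hydroxy-6,8a-dimethyl-3-(propan-2-yl)-1,2,3,3a,4,5,8,8a-octahydroazulen-4-yl (2E)-3-{4-[(tert-butyldimethylsilyl)oxy]phenyl}prop-2-enoate
Conditions: DCC, DMAP, CH2Cl2, 0 °C to rt
Reagents that add atoms: none
Why: Steglich esterification acylates only the secondary C6 hydroxyl; the tertiary C4 hydroxyl does not react and no stereocentre is involved.

Step 21
Reactants: 27 (3R,3aS,4S,8aR)-3-hydroxy-6,8a-dimethyl-3-(propan-2-yl)-1,2,3,3a,4,5,8,8a-octahydroazulen-4-yl (2E)-3-{4-[(tert-butyldimethylsilyl)oxy]phenyl}prop-2-enoate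
Product: 28 (3R,3aS,4S,8aR)-3-hydroxy-6,8a-dimethyl-3-(propan-2-yl)-1,2,3,3a,4,5,8,8a-octahydroazulen-4-yl (2E)-3-(4-hydroxyphenyl)prop-2-enoate
Conditions: Bu4NF, AcOH, THF, 0 °C
Reagents that add atoms: none
Why: Fluoride cleavage of the aryl silyl ether, buffered with acetic acid so that the phenoxide does not attack the cinnamate ester; the alkenes and the tertiary alcohol are untouched.

Compound list
1 | (S)-citronellol, (3S)-3,7-dimethyloct-6-en-1-ol | OCC[C@@H](C)CCC=C(C)C | starting material
2 | tert-butyl{[(3S)-3,7-dimethyloct-6-en-1-yl]oxy}dimethylsilane | CC(C)(C)[Si](C)(C)OCC[C@@H](C)CCC=C(C)C | intermediate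
3 | secondary ozonide of 2, 3,3-dimethyl-5-substituted 1,2,4-trioxolane (mixture at the trioxolane CH) | CC(C)(C)[Si](C)(C)OCC[C@@H](C)CCC1OOC(C)(C)O1 | intermediate (not isolated)
4 | (4S)-6-[(tert-butyldimethylsilyl)oxy]-4-methylhexanal | CC(C)(C)[Si](C)(C)OCC[C@@H](C)CCC=O | intermediate
5 | ethyl diazoacetate | CCOC(=O)C=[N+]=[N-] | starting material
6 | ethyl (6S)-8-[(tert-butyldimethylsilyl)oxy]-6-methyl-3-oxooctanoate | CCOC(=O)CC(=O)CC[C@H](C)CCO[Si](C)(C)C(C)(C)C | intermediate
7 | ethyl (6S)-8-[(tert-butyldimethylsilyl)oxy]-2-diazo-6-methyl-3-oxooctanoate | CCOC(=O)C(=[N+]=[N-])C(=O)CC[C@H](C)CCO[Si](C)(C)C(C)(C)C | intermediate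
8 | ethyl (1R,2R)-2-{2-[(tert-butyldimethylsilyl)oxy]ethyl}-2-methyl-5-oxocyclopentane-1-carboxylate (ester-bearing carbon epimerisable) | CCOC(=O)[C@H]1C(=O)CC[C@]1(C)CCO[Si](C)(C)C(C)(C)C | intermediate
9 | sodium enolate of 8 | [Na+].CCOC(=O)C1=C([O-])CC[C@]1(C)CCO[Si](C)(C)C(C)(C)C | intermediate (not isolated)
10 | ethyl (5R)-5-{2-[(tert-butyldimethylsilyl)oxy]ethyl}-5-methyl-2-[(trifluoromethanesulfonyl)oxy]cyclopent-1-ene-1-carboxylate | CCOC(=O)C1=C(OS(=O)(=O)C(F)(F)F)CC[C@]1(C)CCO[Si](C)(C)C(C)(C)C | intermediate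
11 | ethyl (5R)-5-{2-[(tert-butyldimethylsilyl)oxy]ethyl}-5-methyl-2-(propan-2-yl)cyclopent-1-ene-1-carboxylate | CCOC(=O)C1=C(C(C)C)CC[C@]1(C)CCO[Si](C)(C)C(C)(C)C | intermediate
12 | ethyl (5R)-5-(2-hydroxyethyl)-5-methyl-2-(propan-2-yl)cyclopent-1-ene-1-carboxylate | CCOC(=O)C1=C(C(C)C)CC[C@]1(C)CCO | intermediate
13 | ethyl (5R)-5-methyl-5-(2-oxoethyl)-2-(propan-2-yl)cyclopent-1-ene-1-carboxylate | CCOC(=O)C1=C(C(C)C)CC[C@]1(C)CC=O | intermediate
14 | ethyl (5R)-5-methyl-2-(propan-2-yl)-5-(prop-2-en-1-yl)cyclopent-1-ene-1-carboxylate | CCOC(=O)C1=C(C(C)C)CC[C@]1(C)CC=C | intermediate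
15 | [(5R)-5-methyl-2-(propan-2-yl)-5-(prop-2-en-1-yl)cyclopent-1-en-1-yl]methanol | OCC1=C(C(C)C)CC[C@]1(C)CC=C | intermediate
16 | (5R)-5-methyl-2-(propan-2-yl)-5-(prop-2-en-1-yl)cyclopent-1-ene-1-carbaldehyde | O=CC1=C(C(C)C)CC[C@]1(C)CC=C | intermediate
17 | diisopinocampheylborinic ester of 18 | CC(=C)C[C@@H](OB([C@H]1C[C@H]2C[C@@H]([C@@H]1C)C2(C)C)[C@H]1C[C@H]2C[C@@H]([C@@H]1C)C2(C)C)C1=C(C(C)C)CC[C@]1(C)CC=C | intermediate (not isolated)
18 | (1R)-3-methyl-1-[(5R)-5-methyl-2-(propan-2-yl)-5-(prop-2-en-1-yl)cyclopent-1-en-1-yl]but-3-en-1-ol | CC(=C)C[C@@H](O)C1=C(C(C)C)CC[C@]1(C)CC=C | intermediate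
19 | (4R,8aR)-6,8a-dimethyl-3-(propan-2-yl)-1,2,4,5,8,8a-hexahydroazulen-4-ol | CC1=CC[C@@]2(C)CCC(C(C)C)=C2[C@H](O)C1 | intermediate
20 | (1R,4R,5S,6R)-4,5-epoxydauc-8-en-6-ol (4β,5β-epoxide, 6β-hydroxyl) | CC1=CC[C@@]2(C)CC[C@]3(C(C)C)O[C@]23[C@H](O)C1 | intermediate
21 | (1R,4R,5R)-4,5-epoxydauc-8-en-6-one (4β,5β-epoxide) | CC1=CC[C@@]2(C)CC[C@]3(C(C)C)O[C@]23C(=O)C1 | intermediate
22 | (3R,3aR,8aR)-3-hydroxy-6,8a-dimethyl-3-(propan-2-yl)-2,3,3a,5,8,8a-hexahydroazulen-4(1H)-one | CC1=CC[C@@]2(C)CC[C@@](O)(C(C)C)[C@@H]2C(=O)C1 | intermediate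
23 | (3R,3aS,4S,8aR)-6,8a-dimethyl-3-(propan-2-yl)-1,2,3,3a,4,5,8,8a-octahydroazulene-3,4-diol | CC1=CC[C@@]2(C)CC[C@@](O)(C(C)C)[C@@H]2[C@@H](O)C1 | intermediate
24 | (2E)-3-(4-hydroxyphenyl)prop-2-enoic acid (p-coumaric acid) | OC(=O)/C=C/c1ccc(O)cc1 | starting material
25 | tert-butyldimethylsilyl (2E)-3-{4-[(tert-butyldimethylsilyl)oxy]phenyl}prop-2-enoate | CC(C)(C)[Si](C)(C)OC(=O)/C=C/c1ccc(O[Si](C)(C)C(C)(C)C)cc1 | intermediate (not isolated)
26 | (2E)-3-{4-[(tert-butyldimethylsilyl)oxy]phenyl}prop-2-enoic acid | OC(=O)/C=C/c1ccc(O[Si](C)(C)C(C)(C)C)cc1 | intermediate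
27 | (3R,3aS,4S,8aR)-3-hydroxy-6,8a-dimethyl-3-(propan-2-yl)-1,2,3,3a,4,5,8,8a-octahydroazulen-4-yl (2E)-3-{4-[(tert-butyldimethylsilyl)oxy]phenyl}prop-2-enoate | CC1=CC[C@@]2(C)CC[C@@](O)(C(C)C)[C@@H]2[C@@H](OC(=O)/C=C/c2ccc(O[Si](C)(C)C(C)(C)C)cc2)C1 | intermediate
28 | (3R,3aS,4S,8aR)-3-hydroxy-6,8a-dimethyl-3-(propan-2-yl)-1,2,3,3a,4,5,8,8a-octahydroazulen-4-yl (2E)-3-(4-hydroxyphenyl)prop-2-enoate (CNP0265426.1) | CC1=CC[C@@]2(C)CC[C@@](O)(C(C)C)[C@@H]2[C@@H](OC(=O)/C=C/c2ccc(O)cc2)C1 | target

Total step count: 21 (20 in the main line, 1 for the acid 26).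
Longest linear sequence: 20 steps (steps 1 to 18, 20 and 21).

Steps most likely to fail

Step 17. C5 is created by protonation of a samarium enolate; the proton may enter from the β face and give the cis-fused epimer, and the tertiary aldol may undergo retro-aldol cleavage. The fallback sets out from 20, omits the oxidation and makes the C5–H bond by a stereospecific 1,2-hydride shift instead of an enolate protonation. Silylation (Me3SiCl, Et3N, CH2Cl2) gives the 6-O-trimethylsilyl ether F1. TiCl4 in CH2Cl2 at −78 °C should then open the chelated epoxide at C5 while the C6 hydrogen, which lies anti to the breaking C5–O bond, migrates to the α face of C5 (semipinacol rearrangement of a 2,3-epoxy silyl ether). Loss of the silyl group and aqueous work-up lead to 22, where the route is rejoined.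

Step 15. Oxygen may be delivered to the homoallylic C8=C9 bond, or to the α face if ring B holds the C6 hydroxyl near the plane of the C4=C5 bond, and the tetrasubstituted epoxide may open under the Lewis-acidic conditions.

Step 13. Allyl transfer to the hindered, fully substituted enal may be slow, and face selectivity may erode at the higher temperature then needed. The fallback sets out from 16 and sets C6 by reagent-controlled ketone reduction instead of C–C bond formation. 2-Methylallylmagnesium chloride adds to 16 to give the carbinol as a mixture of C6 epimers F2, and Dess–Martin oxidation gives the methallyl ketone F3. Corey–Bakshi–Shibata reduction with the (S)-configured B-methyl oxazaborolidine and catecholborane (toluene, −78 °C, chosen because it leaves the terminal alkenes alone) should give 18, with which the route continues.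

Further compounds
F1 | step 17 | 6-O-trimethylsilyl ether of 20 | CC1=CC[C@@]2(C)CC[C@]3(C(C)C)O[C@]23[C@H](O[Si](C)(C)C)C1
F2 | step 13 | 3-methyl-1-[(5R)-5-methyl-2-(propan-2-yl)-5-(prop-2-en-1-yl)cyclopent-1-en-1-yl]but-3-en-1-ol, both C1 epimers of the butenol chain | CC(=C)CC(O)C1=C(C(C)C)CC[C@]1(C)CC=C
F3 | step 13 | 3-methyl-1-[(5R)-5-methyl-2-(propan-2-yl)-5-(prop-2-en-1-yl)cyclopent-1-en-1-yl]but-3-en-1-one | CC(=C)CC(=O)C1=C(C(C)C)CC[C@]1(C)CC=C
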